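**Plan**

- Retrosynthesis: the C3 benzoate and the C3–O bond are removed first (α-oxygenation next to a C4 ketone) and the C4 carbinol goes back to an enone carbonyl. The C2–O bond is then cut across a tether from O1, and the remaining para-quinol is traced to a phenol by dearomatisation. The C7 benzoate is carried from the start.
- Forward: 4-hydroxybenzyl alcohol is esterified and dearomatised to the para-quinol (the carbocycle is the old arene; no C–C bond is made). A temporary five-membered dioxaborolane is closed across O1/C2 and exchanged for an acetonide, then C3 is oxygenated and benzoylated, C4 is reduced and the diol is unmasked.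
- Enabling feature: C1 is a tertiary carbinol carbon carrying C7, with a cis oxygen on C2. With O2 and O3 removed and C4 as a ketone, the ring is an achiral 4-hydroxycyclohexa-2,5-dienone with a mirror plane through C1, C4 and C7, so the C2=C3 and C6=C5 arms are enantiotopic.
- Stereochemistry: catalyst-controlled choice of arm fixes C1 and C2 absolutely, and the tether makes them cis. C3 comes from oxidation anti to the cis-fused acetonide, and C4 from axial hydride delivery cis to the C3 benzoate.

Key step: step 3

Numbering: C1–C6 and the exocyclic C7 are those of the target in every compound; the β face is the face of the C1 and C2 oxygens, the α face that of C7.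

Catalyst: the amine–thiourea is defined as the pseudo-enantiomer, quinidine- or quinine-derived, that selects the enone arm that leads to the (1S,2S) boronate.

**Route**

Step 1
Reactants: 1 4-hydroxybenzyl alcohol; 2 benzoic acid
Product: 3 4-hydroxybenzyl benzoate
Conditions: PPh3, diisopropyl azodicarboxylate (DIAD), THF, 0 °C to rt
Reagents that add atoms: benzoic acid (2), O=C(O)c1ccccc1
Why: Mitsunobu esterification, in which the carboxylic acid is a far better pronucleophile than the phenol, so the benzylic oxyphosphonium ion is displaced by benzoate and the phenolic hydroxyl should stay free, as is usual for hydroxybenzyl alcohols.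

Step 2
Reactants: 3 4-hydroxybenzyl benzoate
Product: 4 4-(benzoyloxymethyl)-4-hydroxycyclohexa-2,5-dien-1-one
Conditions: PhI(OAc)2, MeCN/H2O (3:1), 0 °C
Reagents that add atoms: water, O
Why: Oxidative dearomatisation of a para-substituted phenol with a trivalent iodine reagent, in which ligand exchange at iodine and loss of PhI leave an electrophilic ring that water captures at the substituted para carbon to give the achiral para-quinol.

Step 3
Reactants: 4 4-(benzoyloxymethyl)-4-hydroxycyclohexa-2,5-dien-1-one; 5 phenylboronic acid
Product: 7 (1S,2S) cis-fused phenylboronate of 1-(benzoyloxymethyl)-1,2-dihydroxycyclohex-5-en-4-one, via boronic hemiester 6 (not isolated)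
Conditions: PhB(OH)2 (1.2 equiv), 1-[3,5-bis(trifluoromethyl)phenyl]-3-(6'-methoxycinchonan-9-yl)thiourea (10 mol %) in the form, 9-epi-quinidine or 9-epi-quinine, that leads to the (1S,2S) series, 4 Å molecular sieves, toluene, rt
Reagents that add atoms: phenylboronic acid (5), OB(O)c1ccccc1
Why: The tertiary hydroxyl of 4 condenses with PhB(OH)2 to hemiester 6 (the sieves take up the water), the quinuclidine nitrogen of the catalyst binds the remaining B–OH and raises the nucleophilicity of its oxygen while the thiourea hydrogen-bonds the dienone carbonyl, and this oxygen adds to C2 of one enone arm before the enol is protonated at C3. This is the amine–thiourea-catalysed intramolecular oxa-Michael addition of boronic acid hemiesters of γ-hydroxy enones, run in the desymmetrising mode known for tethered oxygen nucleophiles on 4-hydroxycyclohexa-2,5-dienones. The dioxaborolane (C1–O–B–O–C2) closes 5-exo-trig. C2 is set by the tether, which can reach C2 only on the face of O1 and so gives the cis ring fusion, and C1 becomes stereogenic through the choice of arm, which the chiral catalyst controls. The step needs selection between two enantiotopic arms, and the mirror plane of 4 through C1, C4 and C7 ensures that nothing but the catalyst distinguishes them; a second addition is excluded because the single hydroxyl and the boron are tied up in the ring.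

Step 4
Reactants: 7 cis-fused phenylboronate
Product: 8 (1S,2S)-1-(benzoyloxymethyl)-1,2-dihydroxycyclohex-5-en-4-one
Conditions: pinacol (5 equiv), CH2Cl2, rt
Reagents that add atoms: none
Why: Transesterification of a boronic ester with a diol, in which excess pinacol draws the boron into its more stable pinacol ester under neutral conditions that should leave the enone, the β-hydroxy ketone and the benzoate untouched and break no bond to a stereocentre.

Step 5
Reactants: 8 (1S,2S) cis-diol
Product: 9 (1S,2S)-1-(benzoyloxymethyl)-1,2-(isopropylidenedioxy)cyclohex-5-en-4-one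
Conditions: Me2C(OMe)2, camphor-10-sulfonic acid (5 mol %), acetone, 0 °C to rt
Reagents that add atoms: 2,2-dimethoxypropane, COC(C)(C)OC
Why: Acid-catalysed transketalisation (acetonide formation) of a cis-1,2-diol on a six-membered ring, which closes the cis-fused dioxolane readily and retains both C–O bonds, so C1 and C2 are unchanged.

Step 6
Reactants: 9 acetonide enone
Product: 10 (1S,2S)-1-(benzoyloxymethyl)-1,2-(isopropylidenedioxy)-4-(trimethylsilyloxy)cyclohexa-3,5-diene
Conditions: Me3SiOTf, Et3N, CH2Cl2, −78 to 0 °C; crude product used directly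
Reagents that add atoms: trimethylsilyl trifluoromethanesulfonate, C[Si](C)(C)OS(=O)(=O)C(F)(F)F
Why: Soft enolisation to a silyl enol ether, in which the silyl triflate activates the carbonyl and the amine removes a C3 proton (the only enolisable position, since C1 is quaternary), giving the cross-conjugated 2-silyloxydiene without a free enolate that could expel the C2 oxygen.

Step 7
Reactants: 10 silyloxydiene
Product: 13 (1S,2S,3S)-1-(benzoyloxymethyl)-3-hydroxy-1,2-(isopropylidenedioxy)cyclohex-5-en-4-one with the 3-hydroxyl on the α face, via silyloxy epoxide 11 (not isolated), via alpha-silyloxy ketone 12 (not isolated)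
Conditions: mCPBA, CH2Cl2, −20 to 0 °C; then 0.5 M HCl, THF, 0 °C
Reagents that add atoms: 3-chloroperoxybenzoic acid (mCPBA), O=C(OO)c1cccc(Cl)c1
Why: Rubottom oxidation, in which the peracid should epoxidise the electron-rich C3=C4 enol ether bond on the convex α face, anti to the cis-fused dioxolane as cis-dihydrodiol acetonides do, the silyloxy epoxide rearranges with silyl shift to the α-silyloxy ketone, and dilute acid frees the C3 hydroxyl trans to O2.

Step 8
Reactants: 13 3α-hydroxy ketone; 14 benzoyl chloride
Product: 15 (1S,2S,3S)-3-benzoyloxy-1-(benzoyloxymethyl)-1,2-(isopropylidenedioxy)cyclohex-5-en-4-one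
Conditions: BzCl, pyridine, 4-(dimethylamino)pyridine (5 mol %), CH2Cl2, 0 °C
Reagents that add atoms: benzoyl chloride (14), O=C(Cl)c1ccccc1
Why: Acylation of the only free hydroxyl with an acid chloride under nucleophilic catalysis, which forms the ester at oxygen without touching the C3–O bond, so the configuration is retained.

Step 9
Reactants: 15 α-benzoyloxy enone
Product: 16 (1S,2S,3R,4S)-3-benzoyloxy-1-(benzoyloxymethyl)-1,2-(isopropylidenedioxy)cyclohex-5-en-4-ol with the 4-hydroxyl on the β face
Conditions: NaBH4, CeCl3·7H2O, MeOH, −78 °C; quench cold with aqueous NH4Cl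
Reagents that add atoms: none
Why: Luche reduction, in which the cerium-modified borohydride adds 1,2 to the enone and axial delivery to C4 on the convex α face (anti to the dioxolane) should place the new hydroxyl equatorial on the β face, trans to the equatorial C3 benzoate.

Step 10
Reactants: 16 acetonide-protected allylic alcohol
Product: 17 1α-benzoyloxymethyl-3α-benzoyloxycyclohex-5-en-1β,2β,4β-triol (1S,2S,3R,4S)
Conditions: CF3CO2H/H2O (9:1), 0 °C
Reagents that add atoms: none
Why: Acid-catalysed hydrolysis of the isopropylidene ketal, to which benzoates are stable in the cold and in which no bond to a stereocentre is broken.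

**Compound list**

1 | 4-hydroxybenzyl alcohol | OCc1ccc(O)cc1 | starting material
2 | benzoic acid | O=C(O)c1ccccc1 | starting material
3 | 4-hydroxybenzyl benzoate | O=C(OCc1ccc(O)cc1)c1ccccc1 | intermediate
4 | 4-(benzoyloxymethyl)-4-hydroxycyclohexa-2,5-dien-1-one (achiral para-quinol) | O=C1C=CC(O)(COC(=O)c2ccccc2)C=C1 | intermediate
5 | phenylboronic acid | OB(O)c1ccccc1 | starting material
6 | boronic hemiester of 4, (1-{[hydroxy(phenyl)boranyl]oxy}-4-oxocyclohexa-2,5-dien-1-yl)methyl benzoate (not isolated) | O=C1C=CC(COC(=O)c2ccccc2)(OB(O)c2ccccc2)C=C1 | intermediate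
7 | (1S,2S) cis-fused phenylboronate of 1-(benzoyloxymethyl)-1,2-dihydroxycyclohex-5-en-4-one; O1 and O2 on the β face, C3 is CH2 | O=C(OC[C@@]12C=CC(=O)C[C@@H]1OB(c3ccccc3)O2)c1ccccc1 | intermediate
8 | (1S,2S)-1-(benzoyloxymethyl)-1,2-dihydroxycyclohex-5-en-4-one (cis-diol) | O=C(OC[C@@]1(O)C=CC(=O)C[C@@H]1O)c1ccccc1 | intermediate
9 | (1S,2S)-1-(benzoyloxymethyl)-1,2-(isopropylidenedioxy)cyclohex-5-en-4-one (cis-fused acetonide on the β face) | O=C(OC[C@@]12C=CC(=O)C[C@@H]1OC(C)(C)O2)c1ccccc1 | intermediate
10 | (1S,2S)-1-(benzoyloxymethyl)-1,2-(isopropylidenedioxy)-4-(trimethylsilyloxy)cyclohexa-3,5-diene | O=C(OC[C@@]12C=CC(O[Si](C)(C)C)=C[C@@H]1OC(C)(C)O2)c1ccccc1 | intermediate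
11 | 3α,4α-epoxide of 10, C4 carrying OSiMe3 (not isolated) | O=C(OC[C@@]12C=C[C@]3(O[Si](C)(C)C)[C@@H](O3)[C@@H]1OC(C)(C)O2)c1ccccc1 | intermediate
12 | (1S,2S,3S)-1-(benzoyloxymethyl)-1,2-(isopropylidenedioxy)-3α-(trimethylsilyloxy)cyclohex-5-en-4-one (not isolated) | O=C(OC[C@@]12C=CC(=O)[C@@H](O[Si](C)(C)C)[C@@H]1OC(C)(C)O2)c1ccccc1 | intermediate
13 | (1S,2S,3S)-1-(benzoyloxymethyl)-3α-hydroxy-1,2-(isopropylidenedioxy)cyclohex-5-en-4-one | O=C(OC[C@@]12C=CC(=O)[C@@H](O)[C@@H]1OC(C)(C)O2)c1ccccc1 | intermediate
14 | benzoyl chloride | O=C(Cl)c1ccccc1 | starting material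
15 | (1S,2S,3S)-3α-benzoyloxy-1-(benzoyloxymethyl)-1,2-(isopropylidenedioxy)cyclohex-5-en-4-one | O=C(OC[C@@]12C=CC(=O)[C@@H](OC(=O)c3ccccc3)[C@@H]1OC(C)(C)O2)c1ccccc1 | intermediate
16 | (1S,2S,3R,4S)-3α-benzoyloxy-1-(benzoyloxymethyl)-1,2-(isopropylidenedioxy)cyclohex-5-en-4β-ol | O=C(OC[C@@]12C=C[C@H](O)[C@@H](OC(=O)c3ccccc3)[C@@H]1OC(C)(C)O2)c1ccccc1 | intermediate
17 | 1α-benzoyloxymethyl-3α-benzoyloxycyclohex-5-en-1β,2β,4β-triol, (1S,2S,3R,4S) | O=C(OC[C@@]1(O)C=C[C@H](O)[C@@H](OC(=O)c2ccccc2)[C@@H]1O)c1ccccc1 | target

**Count and risks**

Total step count: 10. Longest linear sequence: 10 steps (1 to 17).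

Steps most likely to fail:

Step 3. The catalyst may discriminate poorly between the two enantiotopic arms, or hemiester formation at the hindered tertiary hydroxyl may be slow enough for an unselective background closure to compete. The fallback keeps the O1-tethered C2–O bond formation but changes both tether and catalyst type. It sets out from 4, which is treated with 2-methylpropanal and the enantiomer of 3,3'-bis(2,4,6-triisopropylphenyl)-1,1'-binaphthyl-2,2'-diyl hydrogen phosphate that favours the same arm. The hemiacetal oxygen should then close onto C2 to give the cis-fused 2-isopropyl-1,3-dioxolane F1 (isopropyl exo). Hydrolysis of this acetal in cold aqueous CF3CO2H gives diol 8, where the route is rejoined.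

Step 7. Facial selectivity in the epoxidation of the silyl enol ether may be poor, because the C7 branch on C1 shares the α face with the incoming peracid, so that C3 is formed as a mixture. The fallback sets C3 by substitution instead of by the face of oxidation. It sets out from 10: the 3β-hydroxy ketone F2 (the C3 epimer of 13) formed in the oxidation is separated and esterified with benzoic acid 2 under Mitsunobu conditions (PPh3, DIAD, THF). This installs the benzoate with inversion and comes back to the route at 15, while any 13 is benzoylated as in step 8, so both epimers converge.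

Step 2. The benzoate carbonyl may participate at the para carbon, or benzoate may be lost through a quinone methide during the oxidation, which would scramble the ester and lower the recovery of the quinol. The fallback dearomatises before any acyloxy group is present. It sets out from 1, which is silylated at the primary hydroxyl (tert-butyldimethylsilyl chloride, imidazole, DMF, 0 °C) to 4-[(tert-butyldimethylsilyloxy)methyl]phenol F3. Oxidation with PhI(OAc)2 in MeCN/H2O gives 4-[(tert-butyldimethylsilyloxy)methyl]-4-hydroxycyclohexa-2,5-dien-1-one F4, and HF·pyridine in THF frees 4-hydroxy-4-(hydroxymethyl)cyclohexa-2,5-dien-1-one F5. Its primary hydroxyl is benzoylated selectively over the tertiary one with benzoyl chloride 14 in pyridine at 0 °C, which comes back to the route at 4.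

**Further compounds**

F1 | step 3 | (1S,2S) cis-fused 2-isopropyl-1,3-dioxolane of 1-(benzoyloxymethyl)-1,2-dihydroxycyclohex-5-en-4-one, isopropyl exo | O=C(OC[C@@]12C=CC(=O)C[C@@H]1O[C@@H](C(C)C)O2)c1ccccc1
F2 | step 7 | 1-(benzoyloxymethyl)-3β-hydroxy-1,2-(isopropylidenedioxy)cyclohex-5-en-4-one (C3 epimer of 13) | O=C(OC[C@@]12C=CC(=O)[C@H](O)[C@@H]1OC(C)(C)O2)c1ccccc1
F3 | step 2 | 4-[(tert-butyldimethylsilyloxy)methyl]phenol | CC(C)(C)[Si](C)(C)OCc1ccc(O)cc1
F4 | step 2 | 4-[(tert-butyldimethylsilyloxy)methyl]-4-hydroxycyclohexa-2,5-dien-1-one | CC(C)(C)[Si](C)(C)OCC1(O)C=CC(=O)C=C1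
F5 | step 2 | 4-hydroxy-4-(hydroxymethyl)cyclohexa-2,5-dien-1-one | OCC1(O)C=CC(=O)C=C1
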